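The fused guaiacol ring (ring A) is disconnected from the tetralin at two neighbouring carbons. These are C1 (para to its OH, bound to benzylic C7H2) and C6 (para to its OMe, bound to the diaryl methine C7'). In one flask a 4-bromoguaiacol ether is joined to a chiral four-carbon chain. Negishi coupling forms C1–C7. Acid then opens a temporary tetrahydrofuran (oxygen bridging C9 and C7') to a quinone-methide-like cation that C6 traps, copying the presumed lariciresinol-to-isolariciresinol biosynthesis. The precursor is a 2-aryl-4-(iodomethyl)tetrahydrofuran that already carries the coumarate on C9'. Its ether ring masks C9–OH, so the two hydroxymethyl groups never compete.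

Key step: step 6

Remark on numbering (lignan convention):
- Ring A is the fused aromatic ring (C1–C6) and ring B is the saturated ring of the tetralin.
- C7 is the benzylic CH2, C8 the CH bearing C9H2OH, C8' the CH bearing C9'H2O-acyl, and C7' the CH bearing the pendant aryl group.

Remark on the chemistry: the benzyl-protected building blocks 1, 9 and 11 are taken as commercial.

Step 1
Reactants: 1 4-(benzyloxy)-3-methoxybenzaldehyde; 2 vinylmagnesium bromide
Product: 3 rac-1-[4-(benzyloxy)-3-methoxyphenyl]prop-2-en-1-ol
Conditions: THF, −78 → 0 °C; then sat. aq. NH4Cl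
Reagents that add atoms: none
Why: Grignard 1,2-addition to the aldehyde should give the allylic alcohol as a racemate, whose C7' stereocentre is sorted out in step 2.

Step 2
Reactants: 3 rac-1-[4-(benzyloxy)-3-methoxyphenyl]prop-2-en-1-ol
Product: 4 (R)-[4-(benzyloxy)-3-methoxyphenyl][(2S)-oxiran-2-yl]methanol (erythro epoxy alcohol)
Conditions: Ti(OiPr)4 (cat.), D-(−)-diisopropyl tartrate (cat.), tBuOOH (0.45 equiv), 4 Å molecular sieves, CH2Cl2, −20 °C
Reagents that add atoms: tert-butyl hydroperoxide, CC(C)(C)OO
Why: Sharpless kinetic resolution with the D-tartrate catalyst epoxidises the (S)-enantiomer of 3 much faster than its mirror image, so stopping below half conversion should give erythro 4 as a single enantiomer (C7' fixed by enantiomer selection, C8' by reagent-controlled face selection) while the slow enantiomer stays unchanged and is separated.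

Step 3
Reactants: 4 erythro epoxy alcohol; 5 allyl bromide
Product: 6 (2S)-2-[(R)-[4-(benzyloxy)-3-methoxyphenyl](prop-2-en-1-yloxy)methyl]oxirane
Conditions: NaH, Bu4NI (cat.), THF, 0 °C → rt
Reagents that add atoms: none
Why: Williamson etherification of the sodium alkoxide in an aprotic medium at low temperature should outrun Payne rearrangement and touches no stereocentre.

Step 4
Reactants: 6 epoxy allyl ether
Product: 8 [(2S,3R,4R)-2-[4-(benzyloxy)-3-methoxyphenyl]-4-(iodomethyl)oxolan-3-yl]methanol, via alkyltitanium alkoxide 7 (not isolated)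
Conditions: Cp2TiCl2, Zn dust, THF, rt (gives Cp2TiCl); 6 added; then iodine, 0 °C; cold 1 M HCl work-up
Reagents that add atoms: iodine, [I][I]
Why: In this Nugent–RajanBabu reaction Cp2TiCl (trivalent titanium) opens the epoxide homolytically to the secondary C8' radical, which closes 5-exo-trig onto the allyl group through a chair-like transition state with the C7' aryl group pseudo-equatorial, so that C7' alone sets C8' (side chain trans to aryl) and C8 (C7 cis to C9'), and a second Cp2TiCl captures the primary C7 radical as 7, whose carbon–titanium bond iodine cleaves.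

Step 5
Reactants: 8 iodo alcohol; 9 (E)-3-[4-(benzyloxy)phenyl]prop-2-enoic acid
Product: 10 [(2S,3R,4R)-2-[4-(benzyloxy)-3-methoxyphenyl]-4-(iodomethyl)oxolan-3-yl]methyl (E)-3-[4-(benzyloxy)phenyl]prop-2-enoate
Conditions: DCC, DMAP (cat.), CH2Cl2, 0 °C → rt
Reagents that add atoms: none
Why: Steglich esterification acylates the only free hydroxyl group (C9'–OH, since C9–O is tied up in the ether ring) under conditions too mild to displace the neighbouring primary iodide.

Step 6
Reactants: 10 iodomethyl tetrahydrofuran coumarate; 11 1-(benzyloxy)-4-bromo-2-methoxybenzene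
Product: 14 tri-O-benzyl ether of the target (1S,2R,3R), via alkylzinc iodide 12 (not isolated), via tri-O-benzyl lariciresinol coumarate 13 (not isolated)
Conditions: (a) Zn dust, LiCl, THF, 30 °C; (b) supernatant added to 11, Pd(OAc)2 (cat.), SPhos (cat.), THF, rt → 40 °C; (c) same flask: THF stripped off, CH2Cl2, CF3CO2H, 0 °C → rt; aq. NaHCO3
Reagents that add atoms: none
Why: Zinc inserts into the primary C7–iodine bond of 10 to give 12, which tolerates the ester and the benzylic ether, and zerovalent palladium (formed from Pd(OAc)2 and SPhos) couples it with 11 by oxidative addition into the carbon–bromine bond, transmetalation and reductive elimination (sp3–sp2 Negishi coupling), so that C7 becomes bound to C1 of ring A, the carbon para to the benzyloxy group, with the regiochemistry dictated by the halogen. CF3CO2H then protonates the ring oxygen of 13 and only the C7'–O bond ionises, because it alone gives a cation stabilised by a para-benzyloxy group; this quinone-methide-like ion is attacked by C6 of the newly attached ring A in an intramolecular Friedel–Crafts alkylation, the closest known reaction being the acid-induced isomerisation of lariciresinol-type tetrahydrofuran lignans into aryltetralins. Ring B closes as a six-membered ring in the 6-endo mode with respect to the arene π bond (the C1–C6 bond ends up inside the ring), whereas five-membered ipso closure at C1 is reversible and leads nowhere. C8 and C8' are not touched, and the new stereocentre C7' is controlled by C8' through a chair-like transition state with the pendant aryl group and both CH2O side chains pseudo-equatorial, which should give the 7',8'-trans (7'S) product whatever the configuration of C7' in 13. The step needs attack through C6 (para to OMe) and not C2 (ortho to OMe and flanked on both sides), which electronics and sterics secure, and it needs C–C bond formation to win over re-closure of the ether by C9–OH, which is secured because re-closure is reversible and rearomatisation is not. Opening of the ether sets C9–OH free while C9' keeps its ester, so the two primary alcohols stay differentiated.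

Step 7
Reactants: 14 tri-O-benzyl ether of the target
Product: 15 [(1S,2R,3R)-7-hydroxy-1-(4-hydroxy-3-methoxyphenyl)-3-(hydroxymethyl)-6-methoxy-1,2,3,4-tetrahydronaphthalen-2-yl]methyl (E)-3-(4-hydroxyphenyl)prop-2-enoate (target)
Conditions: BCl3, pentamethylbenzene, CH2Cl2, −78 °C; then water
Reagents that add atoms: none
Why: Lewis-acid debenzylation of aryl benzyl ethers with BCl3 and pentamethylbenzene as a non-basic benzyl-cation scavenger runs at −78 °C, where the cinnamate double bond (which hydrogenolysis would saturate), the ester, the aryl methyl ethers and all stereocentres should survive.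

Compound list
1 | 4-(benzyloxy)-3-methoxybenzaldehyde | O=Cc1ccc(OCc2ccccc2)c(OC)c1 | starting material
2 | vinylmagnesium bromide | C=C[Mg]Br | starting material
3 | rac-1-[4-(benzyloxy)-3-methoxyphenyl]prop-2-en-1-ol | OC(C=C)c1ccc(OCc2ccccc2)c(OC)c1 | intermediate
4 | (R)-[4-(benzyloxy)-3-methoxyphenyl][(2S)-oxiran-2-yl]methanol | O[C@H](c1ccc(OCc2ccccc2)c(OC)c1)[C@@H]1CO1 | intermediate
5 | allyl bromide | C=CCBr | starting material
6 | (2S)-2-[(R)-[4-(benzyloxy)-3-methoxyphenyl](prop-2-en-1-yloxy)methyl]oxirane | C=CCO[C@H](c1ccc(OCc2ccccc2)c(OC)c1)[C@@H]1CO1 | intermediate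
7 | cyclised tetrahydrofuran carrying C9'–O–Ti(Cl)Cp2 and C7–Ti(Cl)Cp2 (Cp drawn σ-bound) | O1[C@H](c2ccc(OCc3ccccc3)c(OC)c2)[C@@H](CO[Ti](Cl)(C2C=CC=C2)C2C=CC=C2)[C@@H](C[Ti](Cl)(C2C=CC=C2)C2C=CC=C2)C1 | intermediate
8 | [(2S,3R,4R)-2-[4-(benzyloxy)-3-methoxyphenyl]-4-(iodomethyl)oxolan-3-yl]methanol | O1[C@H](c2ccc(OCc3ccccc3)c(OC)c2)[C@@H](CO)[C@@H](CI)C1 | intermediate
9 | (E)-3-[4-(benzyloxy)phenyl]prop-2-enoic acid | OC(=O)/C=C/c1ccc(OCc2ccccc2)cc1 | starting material
10 | [(2S,3R,4R)-2-[4-(benzyloxy)-3-methoxyphenyl]-4-(iodomethyl)oxolan-3-yl]methyl (E)-3-[4-(benzyloxy)phenyl]prop-2-enoate | O1[C@H](c2ccc(OCc3ccccc3)c(OC)c2)[C@@H](COC(=O)/C=C/c2ccc(OCc3ccccc3)cc2)[C@@H](CI)C1 | intermediate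
11 | 1-(benzyloxy)-4-bromo-2-methoxybenzene | COc1cc(Br)ccc1OCc1ccccc1 | starting material
12 | alkylzinc iodide of 10 (C7–ZnI in place of C7–iodine, stereocentres unchanged) | O1[C@H](c2ccc(OCc3ccccc3)c(OC)c2)[C@@H](COC(=O)/C=C/c2ccc(OCc3ccccc3)cc2)[C@@H](C[Zn]I)C1 | intermediate
13 | [(2S,3R,4R)-2-[4-(benzyloxy)-3-methoxyphenyl]-4-[[4-(benzyloxy)-3-methoxyphenyl]methyl]oxolan-3-yl]methyl (E)-3-[4-(benzyloxy)phenyl]prop-2-enoate | O1[C@H](c2ccc(OCc3ccccc3)c(OC)c2)[C@@H](COC(=O)/C=C/c2ccc(OCc3ccccc3)cc2)[C@@H](Cc2ccc(OCc3ccccc3)c(OC)c2)C1 | intermediate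
14 | [(1S,2R,3R)-7-(benzyloxy)-1-[4-(benzyloxy)-3-methoxyphenyl]-3-(hydroxymethyl)-6-methoxy-1,2,3,4-tetrahydronaphthalen-2-yl]methyl (E)-3-[4-(benzyloxy)phenyl]prop-2-enoate | COc1cc([C@H]2c3cc(OCc4ccccc4)c(OC)cc3C[C@@H](CO)[C@@H]2COC(=O)/C=C/c2ccc(OCc3ccccc3)cc2)ccc1OCc1ccccc1 | intermediate
15 | [(1S,2R,3R)-7-hydroxy-1-(4-hydroxy-3-methoxyphenyl)-3-(hydroxymethyl)-6-methoxy-1,2,3,4-tetrahydronaphthalen-2-yl]methyl (E)-3-(4-hydroxyphenyl)prop-2-enoate | COc1cc([C@H]2c3cc(O)c(OC)cc3C[C@@H](CO)[C@@H]2COC(=O)/C=C/c2ccc(O)cc2)ccc1O | target

Total step count: 7. Longest linear sequence: 7 steps (1 → 15).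

Steps most likely to fail

Step 6. Zinc insertion may be slow or incomplete, and the organozinc may be protonated before it couples. In the acid stage the cation may be captured by other nucleophiles, or benzyl groups may be partly lost. The fallback reverses the polarity of the first bond formation. It sets out from 10 and 11 and comes back at 13, and from there at 14. Bromide 11 is converted by bromine–lithium exchange (nBuLi, THF, −78 °C) and ZnCl2 into [4-(benzyloxy)-3-methoxyphenyl]zinc chloride F1. This is coupled with the untouched alkyl iodide 10 under cobalt catalysis (CoCl2·2LiCl, TMEDA, THF, 0 °C), a radical-type arylzinc–alkyl halide coupling that needs no metal insertion into 10. After the solvent switch CF3CO2H is added to the same flask, so 13 again goes on to 14 without isolation.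

Step 4. Three things may go wrong:
- The primary radical may abstract hydrogen before titanium captures it.
- The cis selectivity of the ring closure may erode.
- The titanium alkoxide may displace the new iodide.

The fallback avoids both the titanium capture and the iodide. It sets out from 4 and comes back at 13. Epoxy alcohol 4 is O-propargylated (NaH, propargyl bromide, THF) to the propargyl ether F2. Cp2TiCl then triggers a 5-exo-dig closure in which the vinyl radical simply takes up hydrogen. Acidic work-up gives the 4-methylidene tetrahydrofuran alcohol F3, with only C8' set at this stage. Steglich esterification with 9 gives the methylidene ester F4. 9-BBN-H adds to the exocyclic alkene from the face opposite the C9' side chain to give the B-alkyl-9-BBN derivative F5, with C8 set by substrate control. B-alkyl Suzuki–Miyaura coupling with 11 (Pd(dppf)Cl2, K3PO4, DMF/THF/water) gives 13, which after a solvent switch in the same vessel is treated with CF3CO2H as in step 6.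

Step 2. The electron-rich benzylic alcohol may ionise or undergo allylic transposition on the Lewis-acidic titanium catalyst, and the epoxy alcohol may be opened. Either process would erode enantiomeric purity. The fallback separates resolution from epoxidation. It sets out from 3 and comes back at 4, and for the minor epimer at 7. Racemic 3 is resolved by lipase-catalysed acylation (Candida antarctica lipase B, vinyl acetate, MTBE). By the usual size rule for secondary alcohols this acetylates the (R)-enantiomer to the (R)-acetate F6 and leaves the (S)-allylic alcohol F7. Hydroxyl-directed epoxidation of F7 (VO(acac)2, tBuOOH, CH2Cl2) gives mainly 4 together with its threo epimer F8. The epimer need not be removed, because its allyl ether F9 (NaH, 5) gives the same planar C8' radical in step 4 and so converges on 7.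

Further compounds
F1 | step 6 | [4-(benzyloxy)-3-methoxyphenyl]zinc chloride | COc1cc([Zn]Cl)ccc1OCc1ccccc1
F2 | step 4 | (2S)-2-[(R)-[4-(benzyloxy)-3-methoxyphenyl](prop-2-yn-1-yloxy)methyl]oxirane | C#CCO[C@H](c1ccc(OCc2ccccc2)c(OC)c1)[C@@H]1CO1
F3 | step 4 | [(2S,3R)-2-[4-(benzyloxy)-3-methoxyphenyl]-4-methylideneoxolan-3-yl]methanol | O1[C@H](c2ccc(OCc3ccccc3)c(OC)c2)[C@@H](CO)C(=C)C1
F4 | step 4 | [(2S,3R)-2-[4-(benzyloxy)-3-methoxyphenyl]-4-methylideneoxolan-3-yl]methyl (E)-3-[4-(benzyloxy)phenyl]prop-2-enoate | O1[C@H](c2ccc(OCc3ccccc3)c(OC)c2)[C@@H](COC(=O)/C=C/c2ccc(OCc3ccccc3)cc2)C(=C)C1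
F5 | step 4 | B-alkyl-9-BBN derivative of F4 (C7–B bond, C7 cis to C9') | O1[C@H](c2ccc(OCc3ccccc3)c(OC)c2)[C@@H](COC(=O)/C=C/c2ccc(OCc3ccccc3)cc2)[C@@H](CB2C3CCCC2CCC3)C1
F6 | step 2 | (R)-1-[4-(benzyloxy)-3-methoxyphenyl]prop-2-en-1-yl acetate | CC(=O)O[C@@H](c1ccc(OCc2ccccc2)c(OC)c1)C=C
F7 | step 2 | (S)-1-[4-(benzyloxy)-3-methoxyphenyl]prop-2-en-1-ol | O[C@H](c1ccc(OCc2ccccc2)c(OC)c1)C=C
F8 | step 2 | (R)-[4-(benzyloxy)-3-methoxyphenyl][(2R)-oxiran-2-yl]methanol (threo epimer of 4) | O[C@H](c1ccc(OCc2ccccc2)c(OC)c1)[C@H]1CO1
F9 | step 2 | (2R)-2-[(R)-[4-(benzyloxy)-3-methoxyphenyl](prop-2-en-1-yloxy)methyl]oxirane | C=CCO[C@H](c1ccc(OCc2ccccc2)c(OC)c1)[C@H]1CO1
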